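**Plan**
- Retrosynthesis: the four benzyl ethers and the silyl ether are removed last; the aryl–vinyl bond of the stilbene on ring C is cut next (Heck disconnection); ring B is then taken apart completely, cutting C1′–C2′, C2′–C3′, C4′–C5′ and C5′–C6′ (C1′ carries the CH2).
- Enabling feature: ring B is a 4-alkylresorcinol with oxygen on C2′ and C4′ around C3′–H. A vinylketene carbonyl carbon (becoming C2′–OH) joined to an O-substituted alkyne (becoming C3′–H and C4′–O) gives exactly this pattern. What is left, Ar2CH–CH2–C, is a β,β-diarylpropionyl unit hidden in a 4-aryl-3,4-dihydrocoumarin.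
- Forward order: coumarin ring from 5-bromo-o-vanillin; asymmetric 1,4-arylation; lactone opening with O-benzylation; ester to aldehyde to methyl enone to diazo enone; ring B by benzannulation; Heck coupling; desilylation; debenzylation.
- Stereochemistry: the single stereocentre (S) is set by the rhodium/(S)-SEGPHOS conjugate arylation of the coumarin and is not touched afterwards; the (E)-stilbene comes from the Heck reaction.

Key step: step 8

Assumption: triisopropylsilyloxyacetylene is treated as a compound to be made (step 7), and the known sense of induction of Rh/SEGPHOS on coumarins ((R)-ligand gives (R)-4-arylchroman-2-one) is taken to hold here; if it were reversed, the other ligand enantiomer would be used.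

**Step 1**
Reactants: 1 5-bromo-2-hydroxy-3-methoxybenzaldehyde
Product: 3 6-bromo-8-methoxy-2H-chromen-2-one, via hydroxycinnamate 2 (not isolated)
Conditions: Ph3P=CHCO2Et, PhNEt2, reflux
Reagents that add atoms: ethyl (triphenylphosphoranylidene)acetate CCOC(=O)C=P(c1ccccc1)(c1ccccc1)c1ccccc1
Why: Wittig olefination of the salicylaldehyde gives cinnamate 2, which at this temperature isomerises about the alkene and lactonises with loss of ethanol (one-pot Wittig/lactonisation coumarin synthesis); the aryl bromide is inert.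

**Step 2**
Reactants: 3 6-bromo-8-methoxy-2H-chromen-2-one; 4 4-benzyloxy-3-methoxyphenylboronic acid
Product: 5 (4S)-4-[4-(benzyloxy)-3-methoxyphenyl]-6-bromo-8-methoxychroman-2-one
Conditions: Rh(acac)(C2H4)2 (3 mol %), (S)-SEGPHOS, 4 (excess), dioxane/H2O 10:1, 60 °C
Reagents that add atoms: none
Why: Hayashi–Miyaura asymmetric 1,4-addition, in which the aryl-rhodium(I)/bisphosphine complex inserts the C3=C4 bond from one enantioface and water protonates the rhodium enolate, so the ligand alone sets C4 and the (S)-ligand is expected to give the (S)-lactone.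

**Step 3**
Reactants: 5 (4S)-4-[4-(benzyloxy)-3-methoxyphenyl]-6-bromo-8-methoxychroman-2-one
Product: 7 methyl (3S)-3-[4-(benzyloxy)-3-methoxyphenyl]-3-[2-(benzyloxy)-5-bromo-3-methoxyphenyl]propanoate, via hydroxy ester 6 (not isolated)
Conditions: BnBr, K2CO3, NaI (cat.), MeOH/acetone, reflux
Reagents that add atoms: methanol CO; benzyl bromide BrCc1ccccc1
Why: carbonate-mediated methanolysis of the aryl ester opens the lactone and Williamson benzylation traps the phenoxide, which prevents relactonisation and a later oxa-Michael closure onto the enone; the diarylmethine C–H is not acidic under these conditions.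

**Step 4**
Reactants: 7 methyl (3S)-3-[4-(benzyloxy)-3-methoxyphenyl]-3-[2-(benzyloxy)-5-bromo-3-methoxyphenyl]propanoate
Product: 8 (3S)-3-[4-(benzyloxy)-3-methoxyphenyl]-3-[2-(benzyloxy)-5-bromo-3-methoxyphenyl]propanal
Conditions: DIBAL-H (1.1 equiv), CH2Cl2, −78 °C; Rochelle salt work-up
Reagents that add atoms: none
Why: partial ester reduction, in which the tetrahedral aluminium hemiacetal is stable at −78 °C and releases the aldehyde only on work-up; aryl bromide and benzyl ethers do not react.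

**Step 5**
Reactants: 8 (3S)-3-[4-(benzyloxy)-3-methoxyphenyl]-3-[2-(benzyloxy)-5-bromo-3-methoxyphenyl]propanal
Product: 9 (3E,6S)-6-[4-(benzyloxy)-3-methoxyphenyl]-6-[2-(benzyloxy)-5-bromo-3-methoxyphenyl]hex-3-en-2-one
Conditions: Ph3P=CHCOCH3, toluene, 80 °C
Reagents that add atoms: 1-(triphenylphosphoranylidene)propan-2-one CC(=O)C=P(c1ccccc1)(c1ccccc1)c1ccccc1
Why: Wittig reaction with a stabilised ylide, which is (E)-selective and runs under neutral conditions that leave the β-stereocentre alone.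

**Step 6**
Reactants: 9 (3E,6S)-6-[4-(benzyloxy)-3-methoxyphenyl]-6-[2-(benzyloxy)-5-bromo-3-methoxyphenyl]hex-3-en-2-one
Product: 11 (3E,6S)-6-[4-(benzyloxy)-3-methoxyphenyl]-6-[2-(benzyloxy)-5-bromo-3-methoxyphenyl]-1-diazohex-3-en-2-one, via trifluoroacetyl diketone 10 (not isolated)
Conditions: LiHMDS, THF, −78 °C; CF3CO2CH2CF3; then MsN3, Et3N, H2O, MeCN, 25 °C
Reagents that add atoms: methanesulfonyl azide CS(=O)(=O)N=[N+]=[N-]; 2,2,2-trifluoroethyl trifluoroacetate O=C(OCC(F)(F)F)C(F)(F)F (its CF3CO group is retained only in 10)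
Why: detrifluoroacetylative diazo transfer (a Regitz-type reaction), in which kinetic deprotonation at the methyl group and Claisen trifluoroacetylation activate the α′-position and the sulfonyl azide then delivers N2 with loss of the trifluoroacetyl group as the N-acylsulfonamide.

**Step 7**
Reactants: 12 ethyl formate
Product: 15 triisopropylsilyloxyacetylene, via lithium dibromoenolate 13 (not isolated), via lithium ethynolate 14 (not isolated)
Conditions: CH2Br2, LiTMP, THF, −78 °C; LiHMDS; n-BuLi, −78 → 0 °C; TIPSCl, 0 → 25 °C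
Reagents that add atoms: dibromomethane BrCBr; triisopropylsilyl chloride CC(C)[Si](Cl)(C(C)C)C(C)C
Why: Kowalski ester-to-ynolate sequence, in which dibromomethyllithium adds to the formate, enolate 13 undergoes bromine–lithium exchange, the carbenoid rearranges by 1,2-hydrogen shift to ynolate 14 and the bulky chlorosilane silylates on oxygen.

**Step 8**
Reactants: 11 (3E,6S)-6-[4-(benzyloxy)-3-methoxyphenyl]-6-[2-(benzyloxy)-5-bromo-3-methoxyphenyl]-1-diazohex-3-en-2-one; 15 triisopropylsilyloxyacetylene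
Product: 20 2-[(2S)-2-[4-(benzyloxy)-3-methoxyphenyl]-2-[2-(benzyloxy)-5-bromo-3-methoxyphenyl]ethyl]-5-(triisopropylsilyloxy)phenol, via vinylketene 16 (not isolated), via cyclobutenone 17 (not isolated), via dienylketene 18 (not isolated), via cyclohexadienone 19 (not isolated)
Conditions: 15 (3 equiv), degassed ClCH2CH2Cl, hν (365 nm LED, Pyrex), 25 °C; then 80 °C
Reagents that add atoms: none
Why: Irradiation of the diazo ketone band triggers Wolff rearrangement with migration of the alkenyl group to give vinylketene 16, and the electron-rich CH terminus of the silyl ynol ether attacks the ketene carbonyl carbon in a [2+2] cycloaddition to give 4-alkenyl-3-silyloxycyclobutenone 17. On heating, 17 opens by reversible 4π electrocyclic cleavage to dienylketene 18, whose 6π electrocyclisation joins the ketene carbon to the alkene terminus bearing the CH2 group to give dienone 19, and enolisation gives phenol 20. The closest known reaction type is the photochemical Danheiser benzannulation of α,β-unsaturated α′-diazo ketones with alkoxy- and silyloxyalkynes to resorcinol monoethers. The four-membered ring is closed by the ketene–alkyne [2+2] and consumed again, and the benzene ring is closed by the thermal disrotatory 6π closure followed by tautomerisation. No stereocentre remains from the step (the sp3 centres of 17 and 19 disappear on aromatisation), and the diarylmethine centre, two atoms away from the reacting π-system in a sequence of neutral pericyclic events, is expected to be retained. The step needs regiocontrol in the [2+2] event, which the polarity match between the ketene carbonyl carbon and the nucleophilic alkyne terminus provides (OH ortho and OSi para to the CH2), and selective excitation, which irradiation above 350 nm provides because the aryl bromide and benzyl ethers do not absorb there.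

**Step 9**
Reactants: 21 3,5-bis(benzyloxy)benzaldehyde
Product: 22 3,5-bis(benzyloxy)styrene
Conditions: Ph3PCH3Br, KOt-Bu, THF, 0 → 25 °C
Reagents that add atoms: methyltriphenylphosphonium bromide C[P+](c1ccccc1)(c1ccccc1)c1ccccc1.[Br-]
Why: Wittig methylenation of an aromatic aldehyde with the non-stabilised ylide.

**Step 10**
Reactants: 20 2-[(2S)-2-[4-(benzyloxy)-3-methoxyphenyl]-2-[2-(benzyloxy)-5-bromo-3-methoxyphenyl]ethyl]-5-(triisopropylsilyloxy)phenol; 22 3,5-bis(benzyloxy)styrene
Product: 23 2-[(2S)-2-[4-(benzyloxy)-3-methoxyphenyl]-2-{2-(benzyloxy)-5-[(E)-2-(3,5-bis(benzyloxy)phenyl)ethenyl]-3-methoxyphenyl}ethyl]-5-(triisopropylsilyloxy)phenol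
Conditions: Pd2(dba)3 (2.5 mol %), [HP(t-Bu)3]BF4, Cy2NMe, dioxane, 80 °C
Reagents that add atoms: none
Why: Mizoroki–Heck reaction, in which the bulky trialkylphosphine enables oxidative addition of the electron-rich aryl bromide and syn insertion at the terminal alkene carbon followed by syn β-hydride elimination gives the (E)-stilbene; the free phenol and the silyl ether tolerate the amine base.

**Step 11**
Reactants: 23 2-[(2S)-2-[4-(benzyloxy)-3-methoxyphenyl]-2-{2-(benzyloxy)-5-[(E)-2-(3,5-bis(benzyloxy)phenyl)ethenyl]-3-methoxyphenyl}ethyl]-5-(triisopropylsilyloxy)phenol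
Product: 24 4-[(2S)-2-[4-(benzyloxy)-3-methoxyphenyl]-2-{2-(benzyloxy)-5-[(E)-2-(3,5-bis(benzyloxy)phenyl)ethenyl]-3-methoxyphenyl}ethyl]benzene-1,3-diol
Conditions: TBAF, AcOH, THF, 0 °C
Reagents that add atoms: none
Why: fluoride cleavage of the aryl silyl ether, with acetic acid buffering so that the electron-rich resorcinol is not left as a phenoxide.

**Step 12**
Reactants: 24 4-[(2S)-2-[4-(benzyloxy)-3-methoxyphenyl]-2-{2-(benzyloxy)-5-[(E)-2-(3,5-bis(benzyloxy)phenyl)ethenyl]-3-methoxyphenyl}ethyl]benzene-1,3-diol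
Product: 25 4-[(2S)-2-{5-[(E)-2-(3,5-dihydroxyphenyl)ethenyl]-2-hydroxy-3-methoxyphenyl}-2-(4-hydroxy-3-methoxyphenyl)ethyl]benzene-1,3-diol (CNP0254096.1)
Conditions: BCl3 (excess), C6HMe5, CH2Cl2, −78 °C; MeOH quench
Reagents that add atoms: none
Why: Lewis-acid debenzylation with pentamethylbenzene as a non-Lewis-basic benzyl cation scavenger, which at −78 °C should spare the aryl methyl ethers, the stilbene double bond and the stereocentre, whereas hydrogenolysis would reduce the alkene.

**Compound list**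
1 | 5-bromo-2-hydroxy-3-methoxybenzaldehyde | COc1cc(Br)cc(C=O)c1O | starting material
2 | ethyl (2E)-3-(5-bromo-2-hydroxy-3-methoxyphenyl)prop-2-enoate | CCOC(=O)/C=C/c1cc(Br)cc(OC)c1O | intermediate (not isolated)
3 | 6-bromo-8-methoxy-2H-chromen-2-one | COc1cc(Br)cc2ccc(=O)oc12 | intermediate
4 | 4-benzyloxy-3-methoxyphenylboronic acid | COc1cc(B(O)O)ccc1OCc1ccccc1 | starting material
5 | (4S)-4-[4-(benzyloxy)-3-methoxyphenyl]-6-bromo-8-methoxychroman-2-one | COc1cc([C@@H]2CC(=O)Oc3c(OC)cc(Br)cc32)ccc1OCc1ccccc1 | intermediate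
6 | methyl (3S)-3-[4-(benzyloxy)-3-methoxyphenyl]-3-(5-bromo-2-hydroxy-3-methoxyphenyl)propanoate | COc1cc([C@H](CC(=O)OC)c2cc(Br)cc(OC)c2O)ccc1OCc1ccccc1 | intermediate (not isolated)
7 | methyl (3S)-3-[4-(benzyloxy)-3-methoxyphenyl]-3-[2-(benzyloxy)-5-bromo-3-methoxyphenyl]propanoate | COc1cc([C@H](CC(=O)OC)c2cc(Br)cc(OC)c2OCc2ccccc2)ccc1OCc1ccccc1 | intermediate
8 | (3S)-3-[4-(benzyloxy)-3-methoxyphenyl]-3-[2-(benzyloxy)-5-bromo-3-methoxyphenyl]propanal | COc1cc([C@H](CC=O)c2cc(Br)cc(OC)c2OCc2ccccc2)ccc1OCc1ccccc1 | intermediate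
9 | (3E,6S)-6-[4-(benzyloxy)-3-methoxyphenyl]-6-[2-(benzyloxy)-5-bromo-3-methoxyphenyl]hex-3-en-2-one | COc1cc([C@H](C/C=C/C(C)=O)c2cc(Br)cc(OC)c2OCc2ccccc2)ccc1OCc1ccccc1 | intermediate
10 | (5E,8S)-8-[4-(benzyloxy)-3-methoxyphenyl]-8-[2-(benzyloxy)-5-bromo-3-methoxyphenyl]-1,1,1-trifluorooct-5-ene-2,4-dione | COc1cc([C@H](C/C=C/C(=O)CC(=O)C(F)(F)F)c2cc(Br)cc(OC)c2OCc2ccccc2)ccc1OCc1ccccc1 | intermediate (not isolated)
11 | (3E,6S)-6-[4-(benzyloxy)-3-methoxyphenyl]-6-[2-(benzyloxy)-5-bromo-3-methoxyphenyl]-1-diazohex-3-en-2-one | COc1cc([C@H](C/C=C/C(=O)C=[N+]=[N-])c2cc(Br)cc(OC)c2OCc2ccccc2)ccc1OCc1ccccc1 | intermediate (key-step precursor)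
12 | ethyl formate | CCOC=O | starting material
13 | lithium 2,2-dibromoethenolate | [Li+].[O-]C=C(Br)Br | intermediate (not isolated)
14 | lithium ethynolate | [Li+].[O-]C#C | intermediate (not isolated)
15 | triisopropylsilyloxyacetylene | C#CO[Si](C(C)C)(C(C)C)C(C)C | intermediate (key-step precursor)
16 | (3E,6S)-6-[4-(benzyloxy)-3-methoxyphenyl]-6-[2-(benzyloxy)-5-bromo-3-methoxyphenyl]hexa-1,3-dien-1-one | COc1cc([C@H](C/C=C/C=C=O)c2cc(Br)cc(OC)c2OCc2ccccc2)ccc1OCc1ccccc1 | intermediate (not isolated)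
17 | 4-[(1E,4S)-4-[4-(benzyloxy)-3-methoxyphenyl]-4-[2-(benzyloxy)-5-bromo-3-methoxyphenyl]but-1-en-1-yl]-3-(triisopropylsilyloxy)cyclobut-2-en-1-one (both C4 epimers) | COc1cc([C@H](C/C=C/C2C(=O)C=C2O[Si](C(C)C)(C(C)C)C(C)C)c2cc(Br)cc(OC)c2OCc2ccccc2)ccc1OCc1ccccc1 | intermediate (not isolated)
18 | (3E,5E,8S)-8-[4-(benzyloxy)-3-methoxyphenyl]-8-[2-(benzyloxy)-5-bromo-3-methoxyphenyl]-3-(triisopropylsilyloxy)octa-1,3,5-trien-1-one | COc1cc([C@H](C/C=C/C=C(/O[Si](C(C)C)(C(C)C)C(C)C)\C=C=O)c2cc(Br)cc(OC)c2OCc2ccccc2)ccc1OCc1ccccc1 | intermediate (not isolated)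
19 | 6-[(2S)-2-[4-(benzyloxy)-3-methoxyphenyl]-2-[2-(benzyloxy)-5-bromo-3-methoxyphenyl]ethyl]-3-(triisopropylsilyloxy)cyclohexa-2,4-dien-1-one (both C6 epimers) | COc1cc([C@H](CC2C=CC(O[Si](C(C)C)(C(C)C)C(C)C)=CC2=O)c2cc(Br)cc(OC)c2OCc2ccccc2)ccc1OCc1ccccc1 | intermediate (not isolated)
20 | 2-[(2S)-2-[4-(benzyloxy)-3-methoxyphenyl]-2-[2-(benzyloxy)-5-bromo-3-methoxyphenyl]ethyl]-5-(triisopropylsilyloxy)phenol | COc1cc([C@H](Cc2ccc(O[Si](C(C)C)(C(C)C)C(C)C)cc2O)c2cc(Br)cc(OC)c2OCc2ccccc2)ccc1OCc1ccccc1 | intermediate (key-step product)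
21 | 3,5-bis(benzyloxy)benzaldehyde | O=Cc1cc(OCc2ccccc2)cc(OCc2ccccc2)c1 | starting material
22 | 3,5-bis(benzyloxy)styrene | C=Cc1cc(OCc2ccccc2)cc(OCc2ccccc2)c1 | intermediate
23 | 2-[(2S)-2-[4-(benzyloxy)-3-methoxyphenyl]-2-{2-(benzyloxy)-5-[(E)-2-(3,5-bis(benzyloxy)phenyl)ethenyl]-3-methoxyphenyl}ethyl]-5-(triisopropylsilyloxy)phenol | COc1cc([C@H](Cc2ccc(O[Si](C(C)C)(C(C)C)C(C)C)cc2O)c2cc(/C=C/c3cc(OCc4ccccc4)cc(OCc4ccccc4)c3)cc(OC)c2OCc2ccccc2)ccc1OCc1ccccc1 | intermediate
24 | 4-[(2S)-2-[4-(benzyloxy)-3-methoxyphenyl]-2-{2-(benzyloxy)-5-[(E)-2-(3,5-bis(benzyloxy)phenyl)ethenyl]-3-methoxyphenyl}ethyl]benzene-1,3-diol | COc1cc([C@H](Cc2ccc(O)cc2O)c2cc(/C=C/c3cc(OCc4ccccc4)cc(OCc4ccccc4)c3)cc(OC)c2OCc2ccccc2)ccc1OCc1ccccc1 | intermediate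
25 | 4-[(2S)-2-{5-[(E)-2-(3,5-dihydroxyphenyl)ethenyl]-2-hydroxy-3-methoxyphenyl}-2-(4-hydroxy-3-methoxyphenyl)ethyl]benzene-1,3-diol | COc1cc([C@H](Cc2ccc(O)cc2O)c2cc(/C=C/c3cc(O)cc(O)c3)cc(OC)c2O)ccc1O | target

**Totals**
Total step count: 12. Longest linear sequence: 10 steps (steps 1–6, 8, 10–12); steps 7 and 9 are side branches.

**Steps most likely to fail**

Step 8. The photolysis may be inefficient or unselective (light taken up by the aryl ethers, C–Br homolysis), the vinylketene may be intercepted by the phenolic product as its ester, or the cyclobutenone may not relay cleanly to the arene. The fallback gives up de novo construction of ring B and brings it in whole. It sets out from ester 7 and returns at target 25.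
- Heck coupling of 7 with styrene 22 under the step 10 conditions gives the stilbene ester F1.
- Saponification (LiOH, THF/H2O) gives the carboxylic acid F2.
- N-Hydroxyphthalimide and N,N′-diisopropylcarbodiimide convert it into the N-acyloxyphthalimide F3.
- Nickel-catalysed decarboxylative arylation (NiCl2·glyme, 4,4′-di-tert-butyl-2,2′-bipyridine, THF/DMF, 25 °C) with [2,4-bis(benzyloxy)phenyl]zinc chloride F4 gives the hexabenzyl ether F5. F4 is made from purchased 1-bromo-2,4-bis(benzyloxy)benzene by magnesium insertion and transmetallation with ZnCl2. A high nickel loading is used so that capture of the primary radical outruns 1,2-aryl migration.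
- BCl3/pentamethylbenzene under the step 12 conditions then gives 25.

Step 7. The formate adduct may over-add, the ynolate may silylate on carbon, or the small silyl ynol ether may be lost through volatility or hydrolysis on isolation. The fallback replaces the ynolate route by an elimination route to an alkyl ynol ether whose O-alkyl group falls in the final Lewis-acid step. It sets out from diazo enone 11 and returns at target 25.
- Isopropanol, KH and trichloroethylene give 1,2-dichlorovinyl isopropyl ether F6.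
- n-BuLi (2.2 equiv) followed by methanol gives isopropoxyacetylene F7.
- Irradiation of 11 with F7 as in step 8 (excess alkyne evaporated before the thermal stage, because secondary alkyl ynol ethers fragment to ketene on heating) should give the isopropoxy phenol F8.
- Heck coupling with 22 gives the isopropoxy stilbene F9.
- BCl3/pentamethylbenzene with warming from −78 to 0 °C cleaves the four benzyl ethers and the isopropyl ether but not the methyl ethers, giving 25; step 11 is not needed.

Step 2. Insertion into the hindered, electron-rich coumarin may be slow against protodeboronation of the boronic acid, or the facial discrimination may be insufficient. The fallback moves the asymmetric arylation to an open-chain acceptor. It sets out from aldehyde 1 and returns at ester 7.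
- Benzylation of 1 (BnBr, K2CO3, DMF) gives 2-(benzyloxy)-5-bromo-3-methoxybenzaldehyde F10.
- Wittig reaction with methyl (triphenylphosphoranylidene)acetate gives the (E)-cinnamate F11.
- Rhodium(I)/chiral bicyclic diene-catalysed 1,4-addition of boronic acid 4 (KOH, dioxane/H2O), with the diene enantiomer chosen for the (S)-product, gives 7 directly.

**Further compounds**
F1 | step 8 | methyl (3S)-3-[4-(benzyloxy)-3-methoxyphenyl]-3-{2-(benzyloxy)-5-[(E)-2-(3,5-bis(benzyloxy)phenyl)ethenyl]-3-methoxyphenyl}propanoate | COc1cc([C@H](CC(=O)OC)c2cc(/C=C/c3cc(OCc4ccccc4)cc(OCc4ccccc4)c3)cc(OC)c2OCc2ccccc2)ccc1OCc1ccccc1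
F2 | step 8 | (3S)-3-[4-(benzyloxy)-3-methoxyphenyl]-3-{2-(benzyloxy)-5-[(E)-2-(3,5-bis(benzyloxy)phenyl)ethenyl]-3-methoxyphenyl}propanoic acid | COc1cc([C@H](CC(=O)O)c2cc(/C=C/c3cc(OCc4ccccc4)cc(OCc4ccccc4)c3)cc(OC)c2OCc2ccccc2)ccc1OCc1ccccc1
F3 | step 8 | 1,3-dioxoisoindolin-2-yl (3S)-3-[4-(benzyloxy)-3-methoxyphenyl]-3-{2-(benzyloxy)-5-[(E)-2-(3,5-bis(benzyloxy)phenyl)ethenyl]-3-methoxyphenyl}propanoate | COc1cc([C@H](CC(=O)ON2C(=O)c3ccccc3C2=O)c2cc(/C=C/c3cc(OCc4ccccc4)cc(OCc4ccccc4)c3)cc(OC)c2OCc2ccccc2)ccc1OCc1ccccc1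
F4 | step 8 | [2,4-bis(benzyloxy)phenyl]zinc chloride | Cl[Zn]c1ccc(OCc2ccccc2)cc1OCc1ccccc1
F5 | step 8 | 2,4-bis(benzyloxy)-1-[(2S)-2-[4-(benzyloxy)-3-methoxyphenyl]-2-{2-(benzyloxy)-5-[(E)-2-(3,5-bis(benzyloxy)phenyl)ethenyl]-3-methoxyphenyl}ethyl]benzene | COc1cc([C@H](Cc2ccc(OCc3ccccc3)cc2OCc2ccccc2)c2cc(/C=C/c3cc(OCc4ccccc4)cc(OCc4ccccc4)c3)cc(OC)c2OCc2ccccc2)ccc1OCc1ccccc1
F6 | step 7 | 1,2-dichlorovinyl isopropyl ether (alkene geometry immaterial) | CC(C)OC(Cl)=CCl
F7 | step 7 | isopropoxyacetylene | CC(C)OC#C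
F8 | step 7 | 2-[(2S)-2-[4-(benzyloxy)-3-methoxyphenyl]-2-[2-(benzyloxy)-5-bromo-3-methoxyphenyl]ethyl]-5-isopropoxyphenol | COc1cc([C@H](Cc2ccc(OC(C)C)cc2O)c2cc(Br)cc(OC)c2OCc2ccccc2)ccc1OCc1ccccc1
F9 | step 7 | 2-[(2S)-2-[4-(benzyloxy)-3-methoxyphenyl]-2-{2-(benzyloxy)-5-[(E)-2-(3,5-bis(benzyloxy)phenyl)ethenyl]-3-methoxyphenyl}ethyl]-5-isopropoxyphenol | COc1cc([C@H](Cc2ccc(OC(C)C)cc2O)c2cc(/C=C/c3cc(OCc4ccccc4)cc(OCc4ccccc4)c3)cc(OC)c2OCc2ccccc2)ccc1OCc1ccccc1
F10 | step 2 | 2-(benzyloxy)-5-bromo-3-methoxybenzaldehyde | COc1cc(Br)cc(C=O)c1OCc1ccccc1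
F11 | step 2 | methyl (2E)-3-[2-(benzyloxy)-5-bromo-3-methoxyphenyl]prop-2-enoate | COC(=O)/C=C/c1cc(Br)cc(OC)c1OCc1ccccc1
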